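Remark on numbering: atoms are counted as in 11,12-dihydroindolo[2,3-a]carbazole. Each chlorine is meta to its ring nitrogen and para to C4a or C6b, so the chlorines sit on C2 and C9, and the symmetric target is named as the 2,9-dichloro compound throughout.

## Structural features

Borregomycin E (15) is a flat, achiral pentacycle: a central benzene ring (ring C: C4b, C5, C6, C6a, C11a, C11b) is fused to two pyrrole rings (ring B with N12, ring D with N11), and each pyrrole is fused to a chlorobenzene ring (rings A and E). A mirror plane perpendicular to the ring plane passes through the midpoints of the C5–C6 and C11a–C11b bonds, so the two halves are identical 6-chloroindole units; there is no stereocentre, so nothing has to be set or guarded against epimerisation. Ring C carries no hydrogen: methoxy groups sit on C5 and C6, aryl carbons on C4b and C6a, and nitrogen on C11a and C11b. Building this pattern regiochemically cleanly is the real difficulty, because late substitution of a finished indolocarbazole at C5 and C6 is neither selective nor gentle. The fragile points are the electron-rich dimethoxy core with two free N–H groups, which oxidises easily towards the 5,6-quinone, and the two aryl C–Cl bonds, which forbid hydrogenolysis and forcing palladium chemistry late on. The key step uses the fact that the six atoms of ring C pair into three two-carbon units (C11b–C11a, C4b–C5, C6a–C6), each of which can be an alkyne: an ynamide on N12 and two aryl methoxyalkynes. A (2+2+2) cycloaddition then fixes five of the six substituents at once and leaves a single hydrogen, on C11a, where N11 is attached afterwards.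

## Logic of the disconnections

15 to 14: only the N12–S bond is added back. A sulfonyl group on N12 is what makes the ynamide possible, and it shields the electron-rich core until the end. The forward step must cleave it without touching the aryl chlorides or the methyl ethers, which hydroxide does.

14 to 12: the N11–C11a bond is cut, opening ring D to a carbazole that carries a 2-nitroaryl group on C6a. C11a–H is the only unsubstituted position of ring C, and a nitro group is an inert carrier of nitrogen through the organometallic steps. The forward step is a deoxygenative cyclisation that must go to C11a and not to the methoxy-bearing C6, and must not alkylate the new N–H.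

12 to 9 and 11: the bonds C4b–C11b, C5–C6 and C6a–C11a are cut, removing ring C and ring B together. A fully substituted tricyclic arene becomes a tethered diyne and a simple aryl alkyne. The forward step needs cross-selectivity over self-trimerisation and one orientation of 11.

11 to 10 and 7: the aryl–alkyne bond C6a–C6b is cut. The ortho-nitro bromide 10 is an activated coupling partner, and the methoxyalkyne arrives on zinc as 7. The forward step demands that the acetylide is fully on zinc before it meets the nitro group.

9 to 8: the C11a–Si bond is added back. The silyl cap keeps the ynamide terminus inert through the cross-coupling and is removed by fluoride just before the cycloaddition.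

8 to 4 and 7: the aryl–alkyne bond C4a–C4b is cut. Placing this coupling after ynamide formation means the acid-sensitive alkynyl ether is introduced as late as possible and never meets a free N–H, a sulfonyl chloride or hot copper. The forward coupling must tolerate a bulky ortho substituent and leave the ynamide alone.

7 to 5: the C–Zn bond and the triple bond are taken back, through 6, to the acetal 5. One batch of 7 serves both aryl halides, so the two-carbon methoxyalkyne unit is made once. The forward step must consume all of the amide base, so that none is carried into the couplings.

4 to 2 and 3: the N12–C11b bond is cut. The forward step is a copper-catalysed N-alkynylation that must be faster than any reaction at the aryl C–I bond.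

2 to 1: the N12–S bond is cut, back to 1, whose iodine marks C4a and whose chlorine is already on C2.

## Other disconnections considered

Alternative 1: The cut is through C4a–C4b and C6a–C6b, after the two O-methyl groups are taken back to a 5,6-quinone. It leads to the bis-anilino ortho-quinone A3, which an oxidative twofold amination of catechol A2 with 2-bromo-5-chloroaniline A1 would assemble.
- Forward key step: Pd(OAc)2 with KOAc in N,N-dimethylacetamide would give zerovalent palladium, which inserts into both C–Br bonds of A3 in preference to C–Cl. Each arylpalladium bromide palladates the neighbouring quinone C–H (C4b or C6a, the nucleophilic carbon of a vinylogous amide) by a Heck-type or acetate-assisted metalation path. Reductive elimination closes rings B and D to give dione A4, and reductive O-methylation of A4 would finish.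
- In its favour: it uses the mirror symmetry of the target, so one aniline serves for both halves. Both pyrroles form in one flask, no nitrogen protecting group is needed, and the whole route could be about four steps. On step economy and on use of symmetry it is better than the chosen plan, which builds the halves from two different aryl halides in nine steps.
- Against it: an ortho-quinone can oxidise zerovalent palladium and bind it as a catecholate, so catalyst turnover is doubtful. The hindered, electron-poor aniline A1 should add reluctantly to the quinone. The final step must methylate two phenolic oxygens of an air-sensitive hydroquinone in the presence of two N–H groups.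
- Comparison: the chosen plan relies on individually better precedented events on more ordinary functional groups. Alternative 1 stakes everything on a double arylation of a redox-active substrate. Structurally both reach the same ring system; mechanistically the chosen plan is the safer, and in length Alternative 1 wins.

Alternative 2: The cut is through C5–C6, C6a–C11a and C11a–C11b, with C11a supplied by a carbonyl ligand of the metal. Ring C is assembled from the indol-3-yl(methoxy)carbene pentacarbonylchromium complex A5 and the aryl methoxyalkyne A6.
- Forward key step: heating A5 with A6 should insert the alkyne into the chromium–carbene bond, insert a carbonyl ligand, and electrocyclise onto indole C2 to give the 1-hydroxycarbazole A7 (Dötz benzannulation).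
- In its favour: like the chosen plan it builds ring C with all six positions defined in one step from an alkynyl ether, so the two are equal on that point. The orientation rule of the benzannulation (larger alkyne substituent next to the new phenol) is well founded, arguably better than the steric argument for the rhodium insertion. C11a emerges with an oxygen handle, so N11 could be introduced by mild palladium amination of a sulfonate and the aryl bromide instead of a 180 °C deoxygenation; that is a point in its favour.
- Against it: the carbene complex A5 is stoichiometric in a toxic metal. An indol-3-yl carbene is stabilised by the ring nitrogen like an aminocarbene, which slows carbonyl insertion and favours five-membered ring by-products. The end game needs sulfonate formation, a double amination and removal of the [2-(trimethylsilyl)ethoxy]methyl group, which is notoriously stubborn on indole-type nitrogen; that is three steps after the key step against two.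
- Comparison: the overall count would be about eight to nine steps, on a par with the chosen plan. Mechanistically the two share the regiochemical risk of an unsymmetrical alkynyl ether. The chosen plan is catalytic in metal and carries nitrogen N11 in from the start.

Alternative 3: The cut is through N11–C11a and C6–C6a. The precursor A8 is an N-Boc indole with a (2-azidoaryl)ethynyl group on C11b and a 1,2-dimethoxyethenyl group on C4b.
- Forward key step: Ph3PAuNTf2 activates the alkyne of A8, and the azide nitrogen attacks C11a in a 5-endo closure. Loss of dinitrogen gives a gold carbene at C6a, which the enol ether carbon C6 captures in a six-membered closure. Loss of a proton and of gold would give A9, and removal of the Boc group would complete the target.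
- In its favour: the azide-to-gold-carbene chemistry of 2-alkynyl aryl azides is established and runs near room temperature. N11 is installed inside the key step, so no separate hot cyclisation is needed, and only a Boc group has to be removed afterwards. On the mildness and brevity of the end game it is better than the chosen plan.
- Against it: A8 combines an acid-labile enol ether, an energetic aryl azide and a 2-alkynylindole. Making it would need C2 halogenation, a Sonogashira coupling, enol ether formation of undefined geometry and a late azidation, probably nine to eleven steps. The gold carbene could also be intercepted by the Boc carbonyl oxygen or by C5 of the enol ether, and traces of acid could hydrolyse the enol ether.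
- Comparison: both key steps close one pyrrole and ring C. This one forms two bonds where the chosen one forms three, and its precursor is much harder to reach. Neither uses the symmetry. The chosen plan is at least as short overall, while Alternative 3 has the gentler final stages.

Key step: step 7

## Route

Step 1
Reactants: 1 5-chloro-2-iodoaniline
Product: 2 N-(5-chloro-2-iodophenyl)-4-methylbenzenesulfonamide
Conditions: TsCl, pyridine, 0 °C to 40 °C
Reagents that add atoms: 4-methylbenzenesulfonyl chloride (TsCl), Cc1ccc(cc1)S(Cl)(=O)=O
Why: Sulfonylation of the aniline nitrogen; pyridine is base and nucleophilic catalyst for this weakly nucleophilic amine, and the ortho iodine should hold the reaction at the mono-sulfonamide. The acidic N–H is the handle for N-alkynylation and the sulfonyl group later tempers the ynamide.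

Step 2
Reactants: 2 N-(5-chloro-2-iodophenyl)-4-methylbenzenesulfonamide; 3 (bromoethynyl)tri(propan-2-yl)silane
Product: 4 N-(5-chloro-2-iodophenyl)-4-methyl-N-{[tri(propan-2-yl)silyl]ethynyl}benzenesulfonamide
Conditions: CuSO4·5H2O (10 mol%), 1,10-phenanthroline (20 mol%), K2CO3, toluene, 70 °C
Reagents that add atoms: none
Why: Copper-catalysed amidative cross-coupling of a sulfonamide with a 1-bromoalkyne (Ullmann-type N-alkynylation), a standard entry to N-sulfonyl ynamides; reaction of the copper amidate with the bromoalkyne should be much faster at 70 °C than Ullmann or Goldberg chemistry at the aryl C–I bond, and the bulky silyl cap suppresses alkyne homocoupling. No alkynyl ether is present yet, so copper cannot trigger cyclisation to an indole.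

Step 3
Reactants: 5 chloroacetaldehyde dimethyl acetal
Product: 7 (methoxyethynyl)zinc chloride, via lithium methoxyacetylide 6 (not isolated)
Conditions: LiNEt2 (3 equiv, from n-BuLi and Et2NH), THF, 0 °C; then ZnCl2 (2 equiv), 0 °C
Reagents that add atoms: zinc dichloride (ZnCl2), Cl[Zn]Cl
Why: Twofold elimination and metalation: LiNEt2 removes methanol and HCl from 5 and deprotonates the methoxyacetylene so formed to give 6, the standard generation of a lithium alkoxyacetylide from a chloroacetaldehyde acetal, and transmetalation with ZnCl2 gives the milder zinc acetylide 7. One batch is made as a THF solution, kept at 0 °C and divided at once between steps 4 and 6, so that no free lithium acetylide or amide base reaches the sulfonyl ynamide or the nitroarene.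

Step 4
Reactants: 4 N-(5-chloro-2-iodophenyl)-4-methyl-N-{[tri(propan-2-yl)silyl]ethynyl}benzenesulfonamide; 7 (methoxyethynyl)zinc chloride
Product: 8 N-[5-chloro-2-(methoxyethynyl)phenyl]-4-methyl-N-{[tri(propan-2-yl)silyl]ethynyl}benzenesulfonamide
Conditions: 7 (1.5 equiv, THF solution from step 3), Pd(PPh3)4 (5 mol%), THF, 0 °C to rt
Reagents that add atoms: none
Why: Negishi coupling of an alkoxyethynylzinc chloride with an aryl iodide: zerovalent palladium inserts into the C–I bond of 4 (C–Cl untouched), transmetalates with 7 and reductively eliminates to form C4a–C4b. The sulfonyl ynamide has no N–H and cannot be carbopalladated intramolecularly (a four-membered ring would result), so it should be a spectator.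

Step 5
Reactants: 8 N-[5-chloro-2-(methoxyethynyl)phenyl]-4-methyl-N-{[tri(propan-2-yl)silyl]ethynyl}benzenesulfonamide
Product: 9 N-[5-chloro-2-(methoxyethynyl)phenyl]-N-ethynyl-4-methylbenzenesulfonamide
Conditions: Bu4NF (1.1 equiv), wet THF, −20 °C to 0 °C
Reagents that add atoms: none
Why: Fluoride-mediated protodesilylation of a silyl alkyne; silicon on the ynamide sp carbon is cleaved at or below 0 °C, while the methyl alkynyl ether, the sulfonamide and the aryl chloride are inert to fluoride and mild base. The terminal ynamide is kept cold, passed through base-washed silica and used directly.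

Step 6
Reactants: 10 1-bromo-4-chloro-2-nitrobenzene; 7 (methoxyethynyl)zinc chloride
Product: 11 4-chloro-1-(methoxyethynyl)-2-nitrobenzene
Conditions: 7 (1.5 equiv, THF solution from step 3), Pd(PPh3)4 (5 mol%), THF, 0 °C to rt
Reagents that add atoms: none
Why: Negishi coupling as in step 4; the ortho nitro group activates the C–Br bond of 10 for oxidative addition to zerovalent palladium at room temperature, while the C–Cl bond meta to nitro is not activated. The zinc acetylide 7 tolerates the nitro group where the lithium species 6 would not, which is why the acetylide is moved to zinc before it meets 10.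

Step 7
Reactants: 9 N-[5-chloro-2-(methoxyethynyl)phenyl]-N-ethynyl-4-methylbenzenesulfonamide; 11 4-chloro-1-(methoxyethynyl)-2-nitrobenzene
Product: 12 7-chloro-2-(4-chloro-2-nitrophenyl)-3,4-dimethoxy-9-(4-methylbenzenesulfonyl)-9H-carbazole
Conditions: RhCl(PPh3)3 (10 mol%), toluene, 40 °C, slow addition of 9 to 11 (2 equiv)
Reagents that add atoms: none
Why: Crossed alkyne cyclotrimerisation with one tether, the known route from N-alkynyl-2-alkynylanilines and a third alkyne to carbazoles. Monovalent rhodium, after loss of PPh3, binds the ynamide and the tethered alkynyl ether of 9 and couples them oxidatively to a trivalent rhodacyclopentadiene; this forms C4b–C11b between the electrophilic ynamide carbon and the nucleophilic aryl-bearing carbon of the ynol ether and closes ring B as a five-membered ring whose size is fixed by the ortho-phenylene tether. Alkyne 11 then coordinates and inserts, and reductive elimination forms C5–C6 and C6a–C11a, closing ring C as the six-membered ring of a formal (2+2+2) addition and returning monovalent rhodium. No stereocentre is formed. The step needs cross- over homo-selectivity: the diyne reacts intramolecularly first, its slow addition to an excess of 11 keeps self-trimerisation low, and 11, a hindered internal alkyne, should not trimerise alone. It also needs one orientation of 11: the rhodacycle termini are C11a–H and C5–OMe, so the bulky nitroaryl carbon C6a should bond to the unhindered C11a and the small methoxy carbon C6 to C5, which avoids an aryl group wedged between two methoxy groups. Nitro, aryl chloride, sulfonamide and methyl ether groups are inert to RhCl(PPh3)3 at this temperature.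

Step 8
Reactants: 12 7-chloro-2-(4-chloro-2-nitrophenyl)-3,4-dimethoxy-9-(4-methylbenzenesulfonyl)-9H-carbazole
Product: 14 2,9-dichloro-5,6-dimethoxy-12-(4-methylbenzenesulfonyl)-11,12-dihydroindolo[2,3-a]carbazole, via nitrosoarene 13 (not isolated)
Conditions: PPh3 (3 equiv), 1,2-dichlorobenzene, 180 °C
Reagents that add atoms: none
Why: Cadogan reductive cyclisation: PPh3 deoxygenates the nitro group through nitrosoarene 13 to a nitrene or its phosphorus-bound equivalent, which attacks the adjacent C11a–H, the only unsubstituted carbon of ring C, forming N11–C11a and closing ring D. PPh3 in 1,2-dichlorobenzene is chosen over a trialkyl phosphite so that the new N–H cannot be alkylated; the sulfonamide, methyl ethers and aryl chlorides should survive the heat.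

Step 9
Reactants: 14 2,9-dichloro-5,6-dimethoxy-12-(4-methylbenzenesulfonyl)-11,12-dihydroindolo[2,3-a]carbazole
Product: 15 2,9-dichloro-5,6-dimethoxy-11,12-dihydroindolo[2,3-a]carbazole (borregomycin E)
Conditions: KOH, THF/EtOH/H2O, 70 °C, argon
Reagents that add atoms: none
Why: Base hydrolysis of an N-sulfonyl carbazole: the carbazolide is a good leaving group, so hydroxide attacks sulfur and frees N12. The aryl chlorides are not activated for substitution, the methyl ethers are inert, and working under argon limits oxidation of the electron-rich product.

## Compound list

1 | 5-chloro-2-iodoaniline | Nc1cc(Cl)ccc1I | starting material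
2 | N-(5-chloro-2-iodophenyl)-4-methylbenzenesulfonamide | Cc1ccc(cc1)S(=O)(=O)Nc1cc(Cl)ccc1I | intermediate
3 | (bromoethynyl)tri(propan-2-yl)silane | CC(C)[Si](C#CBr)(C(C)C)C(C)C | starting material
4 | N-(5-chloro-2-iodophenyl)-4-methyl-N-{[tri(propan-2-yl)silyl]ethynyl}benzenesulfonamide | Cc1ccc(cc1)S(=O)(=O)N(C#C[Si](C(C)C)(C(C)C)C(C)C)c1cc(Cl)ccc1I | intermediate
5 | chloroacetaldehyde dimethyl acetal (2-chloro-1,1-dimethoxyethane) | COC(CCl)OC | starting material
6 | lithium methoxyacetylide | COC#C[Li] | intermediate (not isolated)
7 | (methoxyethynyl)zinc chloride (made and used as a THF solution) | COC#C[Zn]Cl | intermediate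
8 | N-[5-chloro-2-(methoxyethynyl)phenyl]-4-methyl-N-{[tri(propan-2-yl)silyl]ethynyl}benzenesulfonamide | COC#Cc1ccc(Cl)cc1N(C#C[Si](C(C)C)(C(C)C)C(C)C)S(=O)(=O)c1ccc(C)cc1 | intermediate
9 | N-[5-chloro-2-(methoxyethynyl)phenyl]-N-ethynyl-4-methylbenzenesulfonamide | COC#Cc1ccc(Cl)cc1N(C#C)S(=O)(=O)c1ccc(C)cc1 | intermediate
10 | 1-bromo-4-chloro-2-nitrobenzene | O=[N+]([O-])c1cc(Cl)ccc1Br | starting material
11 | 4-chloro-1-(methoxyethynyl)-2-nitrobenzene | COC#Cc1ccc(Cl)cc1[N+](=O)[O-] | intermediate
12 | 7-chloro-2-(4-chloro-2-nitrophenyl)-3,4-dimethoxy-9-(4-methylbenzenesulfonyl)-9H-carbazole | COc1c(OC)c(-c2ccc(Cl)cc2[N+](=O)[O-])cc2c1c1ccc(Cl)cc1n2S(=O)(=O)c1ccc(C)cc1 | intermediate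
13 | 7-chloro-2-(4-chloro-2-nitrosophenyl)-3,4-dimethoxy-9-(4-methylbenzenesulfonyl)-9H-carbazole | COc1c(OC)c(-c2ccc(Cl)cc2N=O)cc2c1c1ccc(Cl)cc1n2S(=O)(=O)c1ccc(C)cc1 | intermediate (not isolated)
14 | 2,9-dichloro-5,6-dimethoxy-12-(4-methylbenzenesulfonyl)-11,12-dihydroindolo[2,3-a]carbazole | COc1c(OC)c2c3ccc(Cl)cc3[nH]c2c2c1c1ccc(Cl)cc1n2S(=O)(=O)c1ccc(C)cc1 | intermediate
15 | 2,9-dichloro-5,6-dimethoxy-11,12-dihydroindolo[2,3-a]carbazole (borregomycin E) | COc1c(OC)c2c3ccc(Cl)cc3[nH]c2c2[nH]c3cc(Cl)ccc3c12 | target

## Step count and risks

Total step count: 9. Longest linear sequence: 7 steps (steps 1, 2, 4, 5, 7, 8, 9 from compound 1); step 3 supplies the zinc reagent for both couplings and step 6 supplies the second alkyne.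

**Step 7 (key step).**
- Risk: the external alkyne may insert in the reverse orientation, or so slowly that self-reaction of the diyne or vinylidene formation at the terminal ynamide takes over. Alkyne 11 is a hindered partner carrying a coordinating nitro group, and the steric preference between the two rhodacycle termini is not backed by a clear electronic preference.
- Fallback: this sets out from 9 and 5 and returns at 12. It keeps the ring-forming disconnection but forms the C6a–C6b aryl–aryl bond by cross-coupling. Compound 5 would be taken to 6 as in the first half of step 3 and quenched with Me3SiCl to give (methoxyethynyl)trimethylsilane F1. Cycloaddition of 9 with F1 under RhCl(PPh3)3 should give 7-chloro-3,4-dimethoxy-9-(4-methylbenzenesulfonyl)-2-(trimethylsilyl)-9H-carbazole F2; this partner is nitro-free and its steric bias is far larger. Ipso-iododesilylation with ICl would give 7-chloro-2-iodo-3,4-dimethoxy-9-(4-methylbenzenesulfonyl)-9H-carbazole F3. Miyaura borylation with bis(pinacolato)diboron, KOAc and PdCl2[1,1'-bis(diphenylphosphino)ferrocene] would give 7-chloro-3,4-dimethoxy-9-(4-methylbenzenesulfonyl)-2-(4,4,5,5-tetramethyl-1,3,2-dioxaborolan-2-yl)-9H-carbazole F4. Suzuki–Miyaura coupling of F4 with 10 (Pd(PPh3)4, K3PO4) would then give 12.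

**Step 4.**
- Risk: oxidative addition and transmetalation at an iodide flanked by the bulky N-sulfonyl ynamide may be slow. The zinc acetylide would then decay, or the diethylamine and methoxide carried in the solution of 7 would attack the sulfonyl ynamide.
- Fallback: this sets out from 1 and returns at 9, bypassing steps 2, 4 and 5. It installs the alkynyl ether first and makes the N–C(sp) bond with an electrophilic alkyne transfer reagent instead of copper catalysis, so copper-promoted closure to an indole cannot occur. Negishi coupling of 1 with 7 would give 5-chloro-2-(methoxyethynyl)aniline F5. TsCl in pyridine at 0 °C would give N-[5-chloro-2-(methoxyethynyl)phenyl]-4-methylbenzenesulfonamide F6. Deprotonation with KN(SiMe3)2 in toluene and reaction with phenyl[(trimethylsilyl)ethynyl]iodonium trifluoromethanesulfonate would give N-[5-chloro-2-(methoxyethynyl)phenyl]-4-methyl-N-[(trimethylsilyl)ethynyl]benzenesulfonamide F7. Bu4NF would convert F7 into 9.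

**Step 6.**
- Risk: nucleophilic aromatic substitution of the activated bromide of 10 by the diethylamine or methoxide that accompany 7, or electron transfer from organometallic species to the nitro group, may compete with the palladium cycle.
- Fallback: this sets out from 10 and 5 and returns at 11. Compound 5 would be taken to 6 as in the first half of step 3 and quenched with Bu3SnCl, and distillation would give tributyl(methoxyethynyl)stannane F8. This neutral, amine-free alkynyl donor would be joined to 10 by Stille coupling (Pd(PPh3)4, toluene, 80 °C) to give 11.

**Step 8.**
- Risk: the nitrene may attack ipso at the methoxy-bearing C6 with migration or loss of the methoxy group, or the material may degrade at 180 °C; the sulfonyl group next to C11a also crowds the desired site.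
- Fallback: this sets out from 12 and returns at 14, replacing thermal deoxygenation with a catalytic nitrene transfer at low temperature. Reduction with Fe and NH4Cl in EtOH/H2O would give 5-chloro-2-[7-chloro-3,4-dimethoxy-9-(4-methylbenzenesulfonyl)-9H-carbazol-2-yl]aniline F9. Diazotisation and azide transfer with tert-butyl nitrite and Me3SiN3 would give 2-(2-azido-4-chlorophenyl)-7-chloro-3,4-dimethoxy-9-(4-methylbenzenesulfonyl)-9H-carbazole F10. Rh2(O2CC7H15)4 in toluene at 60 °C should convert F10 by C–H amination at C11a into 14.

## Further compounds

F1 | step 7 | (methoxyethynyl)trimethylsilane | COC#C[Si](C)(C)C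
F2 | step 7 | 7-chloro-3,4-dimethoxy-9-(4-methylbenzenesulfonyl)-2-(trimethylsilyl)-9H-carbazole | COc1c(OC)c([Si](C)(C)C)cc2c1c1ccc(Cl)cc1n2S(=O)(=O)c1ccc(C)cc1
F3 | step 7 | 7-chloro-2-iodo-3,4-dimethoxy-9-(4-methylbenzenesulfonyl)-9H-carbazole | COc1c(OC)c(I)cc2c1c1ccc(Cl)cc1n2S(=O)(=O)c1ccc(C)cc1
F4 | step 7 | 7-chloro-3,4-dimethoxy-9-(4-methylbenzenesulfonyl)-2-(4,4,5,5-tetramethyl-1,3,2-dioxaborolan-2-yl)-9H-carbazole | COc1c(OC)c(B3OC(C)(C)C(C)(C)O3)cc2c1c1ccc(Cl)cc1n2S(=O)(=O)c1ccc(C)cc1
F5 | step 4 | 5-chloro-2-(methoxyethynyl)aniline | COC#Cc1ccc(Cl)cc1N
F6 | step 4 | N-[5-chloro-2-(methoxyethynyl)phenyl]-4-methylbenzenesulfonamide | COC#Cc1ccc(Cl)cc1NS(=O)(=O)c1ccc(C)cc1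
F7 | step 4 | N-[5-chloro-2-(methoxyethynyl)phenyl]-4-methyl-N-[(trimethylsilyl)ethynyl]benzenesulfonamide | COC#Cc1ccc(Cl)cc1N(C#C[Si](C)(C)C)S(=O)(=O)c1ccc(C)cc1
F8 | step 6 | tributyl(methoxyethynyl)stannane | CCCC[Sn](CCCC)(CCCC)C#COC
F9 | step 8 | 5-chloro-2-[7-chloro-3,4-dimethoxy-9-(4-methylbenzenesulfonyl)-9H-carbazol-2-yl]aniline | COc1c(OC)c(-c2ccc(Cl)cc2N)cc2c1c1ccc(Cl)cc1n2S(=O)(=O)c1ccc(C)cc1
F10 | step 8 | 2-(2-azido-4-chlorophenyl)-7-chloro-3,4-dimethoxy-9-(4-methylbenzenesulfonyl)-9H-carbazole | COc1c(OC)c(-c2ccc(Cl)cc2N=[N+]=[N-])cc2c1c1ccc(Cl)cc1n2S(=O)(=O)c1ccc(C)cc1
A1 | alternative 1 | 2-bromo-5-chloroaniline | Nc1cc(Cl)ccc1Br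
A2 | alternative 1 | benzene-1,2-diol (catechol) | Oc1ccccc1O
A3 | alternative 1 | 4,5-bis(2-bromo-5-chloroanilino)cyclohexa-3,5-diene-1,2-dione | O=C1C=C(Nc2cc(Cl)ccc2Br)C(Nc2cc(Cl)ccc2Br)=CC1=O
A4 | alternative 1 | 2,9-dichloro-11,12-dihydroindolo[2,3-a]carbazole-5,6-dione | O=C1C(=O)c2c(-c3[nH]c4cc(Cl)ccc4c31)[nH]c1cc(Cl)ccc21
A5 | alternative 2 | pentacarbonyl[(6-chloro-1-{[2-(trimethylsilyl)ethoxy]methyl}-1H-indol-3-yl)(methoxy)methylidene]chromium | COC(c1cn(COCC[Si](C)(C)C)c2cc(Cl)ccc12)=[Cr](=C=O)(=C=O)(=C=O)(=C=O)=C=O
A6 | alternative 2 | 2-bromo-4-chloro-1-(methoxyethynyl)benzene | COC#Cc1ccc(Cl)cc1Br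
A7 | alternative 2 | 2-(2-bromo-4-chlorophenyl)-7-chloro-3,4-dimethoxy-9-{[2-(trimethylsilyl)ethoxy]methyl}-9H-carbazol-1-ol | COc1c(OC)c(-c2ccc(Cl)cc2Br)c(O)c2c1c1ccc(Cl)cc1n2COCC[Si](C)(C)C
A8 | alternative 3 | tert-butyl 2-[(2-azido-4-chlorophenyl)ethynyl]-6-chloro-3-[(E)-1,2-dimethoxyethenyl]-1H-indole-1-carboxylate (drawn as the E isomer; either geometry would serve) | CO/C=C(/OC)c1c(C#Cc2ccc(Cl)cc2N=[N+]=[N-])n(C(=O)OC(C)(C)C)c2cc(Cl)ccc12
A9 | alternative 3 | tert-butyl 2,9-dichloro-5,6-dimethoxy-11H-indolo[2,3-a]carbazole-12-carboxylate | COc1c(OC)c2c3ccc(Cl)cc3[nH]c2c2c1c1ccc(Cl)cc1n2C(=O)OC(C)(C)C
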